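Amounts of substrate and product after 8.0 min are what these two flasks are run for, and Saturday's differs from Wednesday's in its charge of free catalyst.

    free catalyst ⇌ dormant form (K1 = 0.32, k1 = 0.00120 s⁻¹)
    substrate + catalyst intermediate A ⇌ catalyst intermediate B (K2 = 110 M⁻¹, k2 = 44.8 M⁻¹ s⁻¹)
    partner + free catalyst ⇌ catalyst intermediate A (K3 = 1560 M⁻¹, k3 = 30.3 M⁻¹ s⁻¹)
    catalyst intermediate B ⇌ free catalyst + product (K4 = 0.0228 M, k4 = 0.343 s⁻¹)

- Saturday's: substrate 0.020 M; partner 0.0220 M; free catalyst 0.22 mM; time 8.0 min
- Wednesday's: substrate 0.020 M; partner 0.0220 M; free catalyst 0.15 mM; time 8.0 min

* which of these there is most of at the end, counted by the substrate in it, Saturday's (product / catalyst intermediate B / substrate)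
* which of these there is most of at the end, counted by the substrate in it, Wednesday's (product / catalyst intermediate B / substrate)
* the largest of these amounts at the end, in percent of the substrate charged, Saturday's
* the largest of these amounts at the end, in percent of the substrate charged, Wednesday's

The bench rule takes the smallest first-order constant of the working round, with partner and substrate counted at their charge as pseudo-first-order, as the rate-limiting step and lets each catalyst turn over at that rate. Here that is step 4, with 0.343 s⁻¹. Applied to Wednesday's flask, the rule asks for 123% of the charged substrate and reaches the full charge at 6.48 min.

The rule needs the other steps far faster than step 4, and the charges lie beyond that border. Step 3 with its partner stands at 1.94 times k4, and step 2 with its substrate at 2.61 times. Moreover, catalyst intermediate B returns through step 2 faster than it gives product, by a ratio of 1.19. So each turnover takes on average 2.19 passes of step 2.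

Adding the stops gives 6.86 s at the charge. This is the cycle time, the time one catalyst needs per turnover: the wait of free catalyst for partner, plus the wait of catalyst intermediate A for substrate times the passes, plus the stay of catalyst intermediate B summed over those passes. It holds c(partner) and c(substrate), so it lengthens as they fall.

Catalyst charge times running time over cycle time gives 10.5 mM of product in Wednesday's flask and 15.4 mM in Saturday's. Taking the cycle time instead where half of that product stands gives 8.20 s for Wednesday's and 9.19 s for Saturday's. My reckoning is therefore product at 57.4% in Saturday's flask, and in Wednesday's product at 43.9%, leaving substrate at 56.1%. It omits the dormant form and the way back of steps 3 and 4.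

The forecast gives product at 52% for Saturday's and substrate at 60% for Wednesday's, for a cycle “slowing as both are depleted and as product pushes back on the free catalyst”.

Saturday's flask ends with product at 52.5% and Wednesday's with substrate at 59.9%. My product figure stands 4.9 percentage points above the flask's product in Saturday's and 4.1 points above it in Wednesday's. At 4.00 min, Wednesday's flask holds substrate at 77.2% and partner at 79.1%, which puts the cycle time at 7.97 s, longer than the 6.86 s at the charge.

For a flask like Wednesday's but charged with 6.0 × 10⁻⁵ M of free catalyst, the cycle time at the charge gives 4.20 mM of product, and at half of that it is 7.30 s, giving product at 19.7% of the substrate charged. That flask ends with product at 18.2% and substrate at 81.6%.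

The rate constants were set for the occasion; the flask was simulated.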